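**Retrosynthetic overview**
- The target comes from its tetra-O-methyl ether by one global O-demethylation at the very end.
- The pyranone ring C is the only ring built; it is closed last by oxidative cyclisation of a 2'-hydroxychalcone. Rings A, B and the benzoic acid ring D are bought as arenes.
- The chalcone Cα–Cβ bond is the key bond: an intermolecular Claisen–Schmidt aldol condensation joins a biaryl methyl ketone to 4-methoxybenzaldehyde.
- The biaryl ketone comes from ortho-acylation of a symmetrical 4-aryl-3,5-dimethoxyphenol; the symmetry fixes the aryl group at C6 rather than C8 of the flavone.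
- The biaryl comes from Suzuki coupling of a 4-iodo-3,5-dimethoxyphenyl silyl ether (from 3,5-dimethoxyphenol by directed metalation) with 2-methoxy-5-(methoxycarbonyl)phenylboronic acid.

Assumption: the SMILES carries no stereodescriptor, the molecule has no stereocentre, and the biaryl axis (three small ortho OH groups) rotates freely at room temperature, so the target is made as the single achiral compound drawn.

**Step 1**
Reactants: 1 3,5-dimethoxyphenol
Product: 2 (3,5-dimethoxyphenoxy)tri(propan-2-yl)silane
Conditions: TIPSCl (1.1 equiv), imidazole (2 equiv), DMF, rt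
Reagents that add atoms: chlorotri(propan-2-yl)silane (TIPSCl), CC(C)[Si](Cl)(C(C)C)C(C)C
Why: Silyl etherification of the only phenol gives a bulky TIPS ether that survives n-BuLi and shields its own ortho positions from metalation.

**Step 2**
Reactants: 2 (3,5-dimethoxyphenoxy)tri(propan-2-yl)silane
Product: 4 (4-iodo-3,5-dimethoxyphenoxy)tri(propan-2-yl)silane, via aryllithium 3 (not isolated)
Conditions: n-BuLi (1.2 equiv), THF, 0 °C to rt, 2 h; then I2, THF, −78 °C to rt
Reagents that add atoms: iodine, II
Why: Directed ortho-metalation removes the proton flanked by the two methoxy groups (cooperative direction, OTIPS too bulky to direct), and iodinolysis of the aryllithium gives the symmetrical iodide.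

**Step 3**
Reactants: 4 (4-iodo-3,5-dimethoxyphenoxy)tri(propan-2-yl)silane; 5 [2-methoxy-5-(methoxycarbonyl)phenyl]boronic acid
Product: 6 methyl 3-{2,6-dimethoxy-4-[tri(propan-2-yl)silyloxy]phenyl}-4-methoxybenzoate
Conditions: Pd(OAc)2 (5 mol%), SPhos (10 mol%), K3PO4 (3 equiv), toluene/H2O 10:1, 90 °C
Reagents that add atoms: none
Why: Suzuki–Miyaura cross-coupling in which the electron-rich SPhos ligand lets zerovalent palladium insert into the hindered di-ortho-methoxy aryl iodide and deliver the tri-ortho-substituted biaryl without harming the ester or silyl ether.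

**Step 4**
Reactants: 6 methyl 3-{2,6-dimethoxy-4-[tri(propan-2-yl)silyloxy]phenyl}-4-methoxybenzoate
Product: 7 methyl 3-(4-hydroxy-2,6-dimethoxyphenyl)-4-methoxybenzoate
Conditions: Bu4NF (1.2 equiv), AcOH (1.2 equiv), THF, 0 °C to rt
Reagents that add atoms: none
Why: Fluoride-mediated desilylation driven by Si–F bond formation, buffered with AcOH so the methyl ester is untouched.

**Step 5**
Reactants: 7 methyl 3-(4-hydroxy-2,6-dimethoxyphenyl)-4-methoxybenzoate
Product: 9 methyl 3-(3-acetyl-4-hydroxy-2,6-dimethoxyphenyl)-4-methoxybenzoate, via aryl acetate 8 (not isolated)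
Conditions: Ac2O (3 equiv), BF3·OEt2 (4 equiv), 80 °C, 3 h; then ice-water
Reagents that add atoms: acetic anhydride, CC(=O)OC(C)=O
Why: O-acetylation followed by BF3-promoted Fries rearrangement (Friedel–Crafts acylation) puts the acetyl group ortho to the phenol; the ring is symmetrical with its para position blocked, so only one C-acyl product can form, and the electron-poor benzoate ring does not react.

**Step 6**
Reactants: 9 methyl 3-(3-acetyl-4-hydroxy-2,6-dimethoxyphenyl)-4-methoxybenzoate
Product: 10 3-(3-acetyl-4-hydroxy-2,6-dimethoxyphenyl)-4-methoxybenzoic acid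
Conditions: LiOH·H2O (5 equiv), THF/MeOH/H2O, 50 °C; then 1 M HCl
Reagents that add atoms: lithium hydroxide, [Li+].[OH-]
Why: Ester saponification done before the aldol step so that the strongly basic condensation starts from one defined carboxylate; ketone and aryl ethers are inert.

**Step 7**
Reactants: 10 3-(3-acetyl-4-hydroxy-2,6-dimethoxyphenyl)-4-methoxybenzoic acid; 11 4-methoxybenzaldehyde
Product: 13 3-{4-hydroxy-2,6-dimethoxy-3-[(2E)-3-(4-methoxyphenyl)prop-2-enoyl]phenyl}-4-methoxybenzoic acid, via aldol adduct 12 (not isolated)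
Conditions: KOH (50% aq, 15 equiv), EtOH, rt, 48 h; then 2 M HCl to pH 2
Reagents that add atoms: none
Why: Claisen–Schmidt crossed aldol condensation, the key fragment-joining step: the methyl ketone enolate adds to the non-enolisable aldehyde and E1cB loss of water gives the thermodynamically favoured E-enone.

**Step 8**
Reactants: 13 3-{4-hydroxy-2,6-dimethoxy-3-[(2E)-3-(4-methoxyphenyl)prop-2-enoyl]phenyl}-4-methoxybenzoic acid
Product: 15 3-[5,7-dimethoxy-2-(4-methoxyphenyl)-4-oxo-4H-chromen-6-yl]-4-methoxybenzoic acid, via flavanone 14 (not isolated)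
Conditions: I2 (10 mol%), DMSO, 130 °C, 3 h
Reagents that add atoms: none
Why: Oxa-Michael closure of the only free ortho-phenol to the flavanone and iodine-catalysed dehydrogenation with DMSO as terminal oxidant give the flavone; the other ortho oxygen is methylated, so the aryl group can only end up at C6.

**Step 9**
Reactants: 15 3-[5,7-dimethoxy-2-(4-methoxyphenyl)-4-oxo-4H-chromen-6-yl]-4-methoxybenzoic acid
Product: 16 3-[5,7-dihydroxy-2-(4-hydroxyphenyl)-4-oxo-4H-chromen-6-yl]-4-hydroxybenzoic acid
Conditions: BBr3 (12 equiv), CH2Cl2, −78 °C to rt, 24 h; then ice-water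
Reagents that add atoms: none
Why: Lewis-acid ether cleavage (BBr3 demethylation) removes all four aryl methyl ethers under aprotic conditions at or below room temperature, which avoids Wessely–Moser scrambling of the 6-aryl group; aqueous work-up frees the phenols and the acid.

**Compound list**
1 | 3,5-dimethoxyphenol | COc1cc(O)cc(OC)c1 | starting material
2 | (3,5-dimethoxyphenoxy)tri(propan-2-yl)silane | COc1cc(O[Si](C(C)C)(C(C)C)C(C)C)cc(OC)c1 | intermediate
3 | {2,6-dimethoxy-4-[tri(propan-2-yl)silyloxy]phenyl}lithium | [Li]c1c(OC)cc(O[Si](C(C)C)(C(C)C)C(C)C)cc1OC | intermediate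
4 | (4-iodo-3,5-dimethoxyphenoxy)tri(propan-2-yl)silane | COc1cc(O[Si](C(C)C)(C(C)C)C(C)C)cc(OC)c1I | intermediate
5 | [2-methoxy-5-(methoxycarbonyl)phenyl]boronic acid | COC(=O)c1ccc(OC)c(B(O)O)c1 | starting material
6 | methyl 3-{2,6-dimethoxy-4-[tri(propan-2-yl)silyloxy]phenyl}-4-methoxybenzoate | COC(=O)c1ccc(OC)c(-c2c(OC)cc(O[Si](C(C)C)(C(C)C)C(C)C)cc2OC)c1 | intermediate
7 | methyl 3-(4-hydroxy-2,6-dimethoxyphenyl)-4-methoxybenzoate | COC(=O)c1ccc(OC)c(-c2c(OC)cc(O)cc2OC)c1 | intermediate
8 | methyl 3-[4-(acetyloxy)-2,6-dimethoxyphenyl]-4-methoxybenzoate | COC(=O)c1ccc(OC)c(-c2c(OC)cc(OC(C)=O)cc2OC)c1 | intermediate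
9 | methyl 3-(3-acetyl-4-hydroxy-2,6-dimethoxyphenyl)-4-methoxybenzoate | COC(=O)c1ccc(OC)c(-c2c(OC)cc(O)c(C(C)=O)c2OC)c1 | intermediate
10 | 3-(3-acetyl-4-hydroxy-2,6-dimethoxyphenyl)-4-methoxybenzoic acid | O=C(O)c1ccc(OC)c(-c2c(OC)cc(O)c(C(C)=O)c2OC)c1 | intermediate
11 | 4-methoxybenzaldehyde | COc1ccc(C=O)cc1 | starting material
12 | 3-{4-hydroxy-3-[3-hydroxy-3-(4-methoxyphenyl)propanoyl]-2,6-dimethoxyphenyl}-4-methoxybenzoic acid (racemic) | O=C(O)c1ccc(OC)c(-c2c(OC)cc(O)c(C(=O)CC(O)c3ccc(OC)cc3)c2OC)c1 | intermediate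
13 | 3-{4-hydroxy-2,6-dimethoxy-3-[(2E)-3-(4-methoxyphenyl)prop-2-enoyl]phenyl}-4-methoxybenzoic acid | O=C(O)c1ccc(OC)c(-c2c(OC)cc(O)c(C(=O)/C=C/c3ccc(OC)cc3)c2OC)c1 | intermediate
14 | 3-[5,7-dimethoxy-2-(4-methoxyphenyl)-4-oxo-3,4-dihydro-2H-chromen-6-yl]-4-methoxybenzoic acid (racemic) | O=C(O)c1ccc(OC)c(-c2c(OC)cc3OC(c4ccc(OC)cc4)CC(=O)c3c2OC)c1 | intermediate
15 | 3-[5,7-dimethoxy-2-(4-methoxyphenyl)-4-oxo-4H-chromen-6-yl]-4-methoxybenzoic acid | O=C(O)c1ccc(OC)c(-c2c(OC)cc3oc(-c4ccc(OC)cc4)cc(=O)c3c2OC)c1 | intermediate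
16 | 3-[5,7-dihydroxy-2-(4-hydroxyphenyl)-4-oxo-4H-chromen-6-yl]-4-hydroxybenzoic acid | O=C(O)c1ccc(O)c(-c2c(O)cc3oc(-c4ccc(O)cc4)cc(=O)c3c2O)c1 | target

**Totals**
Total step count: 9. Longest linear sequence: 9 steps (1 to 16); compounds 5 and 11 are bought.

**Steps most likely to fail, with fallbacks**

Step 3 (hindered Suzuki coupling). Oxidative addition into the electron-rich, doubly ortho-substituted iodide 4 may be slow, and boronic acid 5 may protodeboronate. The fallback is a Negishi coupling with reversed polarity that sets out from compound 2. Compound 2 is lithiated as in step 2 to aryllithium 3 and treated with ZnCl2 (THF, 0 °C) to give chloro{2,6-dimethoxy-4-[tri(propan-2-yl)silyloxy]phenyl}zinc F1. F1 is coupled with commercial methyl 3-bromo-4-methoxybenzoate (COC(=O)c1ccc(OC)c(Br)c1) using Pd(OAc)2/SPhos in THF at 60 °C. The product is compound 6, where the route is rejoined; iodide 4 and the boronic acid are bypassed.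

Step 5 (acetylation and Fries rearrangement). BF3 at 80 °C may rearrange incompletely or cleave the methoxy group next to the new ketone. The fallback replaces acyl-cation chemistry with a Houben–Hoesch reaction that sets out from compound 7. MeCN, dry HCl and ZnCl2 in Et2O at 0 °C add the nitrile carbon to the same unique ortho position, and methyl 3-[4-hydroxy-3-(1-iminioethyl)-2,6-dimethoxyphenyl]-4-methoxybenzoate chloride F2 precipitates. Warming F2 in water at 80 °C hydrolyses the ketiminium salt to compound 9, where the route is rejoined.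

Step 9 (fourfold demethylation). One-pot BBr3 cleavage may stop at partly methylated material or give a hard-to-purify mixture. The fallback is a two-stage sequence with a different mechanism that sets out from compound 15. BCl3 (CH2Cl2, 0 °C) removes only the chelated 5-O-methyl group to give 3-[5-hydroxy-7-methoxy-2-(4-methoxyphenyl)-4-oxo-4H-chromen-6-yl]-4-methoxybenzoic acid F3. The three remaining methyl ethers are then cleaved by SN2 attack of thiolate at the methyl carbons (NaSEt, DMF, 120 °C; then dilute HCl). This last operation is basic, so acid-induced ring-opening isomerisation is excluded. It delivers compound 16, the target.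

**Further compounds**
F1 | step 3 | chloro{2,6-dimethoxy-4-[tri(propan-2-yl)silyloxy]phenyl}zinc | Cl[Zn]c1c(OC)cc(O[Si](C(C)C)(C(C)C)C(C)C)cc1OC
F2 | step 5 | methyl 3-[4-hydroxy-3-(1-iminioethyl)-2,6-dimethoxyphenyl]-4-methoxybenzoate chloride | COC(=O)c1ccc(OC)c(-c2c(OC)cc(O)c(C(C)=[NH2+])c2OC)c1.[Cl-]
F3 | step 9 | 3-[5-hydroxy-7-methoxy-2-(4-methoxyphenyl)-4-oxo-4H-chromen-6-yl]-4-methoxybenzoic acid | O=C(O)c1ccc(OC)c(-c2c(OC)cc3oc(-c4ccc(OC)cc4)cc(=O)c3c2O)c1
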